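Compound numbers 1–31 follow the order of the steps below and are used throughout. Locants: oxolane O1, C2 (bears ring B), C3 (bears CH2OH), C4 (bears the ring-A benzyl group), C5. Ring A is the guaiacyl ring of the benzyl group, ring B the arene on oxolane C2 (also the benzo ring of the inner dihydrobenzofuran), ring C the benzo ring of the outer dihydrobenzofuran, ring D the terminal guaiacyl ring. Each dihydrobenzofuran is numbered O1, C2 (aryl), C3 (one-carbon substituent), C3a.

## Analysis of the target

The target 31 is a linear tetramer of guaiacyl units: a 2,3,4-trisubstituted oxolane whose ring B is the benzo ring of a 2-aryl-3-(hydroxymethyl)-7-methoxy-2,3-dihydrobenzofuran (inner), whose 2-aryl group (ring C) is the benzo ring of a second such unit (outer) ending in ring D. It has seven stereocentres in three groups insulated from one another by arenes: oxolane C2, C3 and C4 are all R with the three substituents on one face (all-cis), the inner dihydrobenzofuran is (2R,3S)-trans and the outer one (2S,3R)-trans, so the two dihydrobenzofurans have opposite absolute sense. Because the groups cannot pass stereochemical information to each other, each needs its own source of absolute configuration, and isomers that differ only in the relation between remote groups will be hard to separate. The all-cis oxolane is the contra-thermodynamic arrangement, so it must be made under kinetic control and kept away from acid, since ionisation of the benzylic C2–O1 bond would epimerise C2. Further sensitive features are two free phenols, each para to a benzylic ether carbon (phenoxide plus heat opens these through quinone methides), three primary alcohols, four electron-rich arenes and three ring benzylic C–O bonds that limit hydrogenolysis and oxidants. The strategy rests on the fact that oxolane C3 bears a one-carbon substituent and can be a malonate carbon, while C4 bears an arylmethyl group and can be an alkyne carbon, so that O1–C2, C3–C4 and the bond from the benzylic carbon to ring A can be formed around a propargyl alkoxide in one operation. After that only C2 is a primary stereocentre, and C3 and C4 follow by adding hydrogen to a C3=C4 bond on the face away from ring B.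

## Retrosynthetic reasoning

**Deprotection.** Target 31 is traced back to tribenzyl ether 30 by cutting three O–benzyl bonds (phenols of rings A and D, oxolane hydroxymethyl group). Benzyl is chosen for all three because hydrogenolysis is neutral: acid would epimerise oxolane C2 and hot base would open the benzylic ethers para to the phenols. The forward step must cleave three benzyl ethers and leave three ring benzylic C–O bonds.

**Oxidation level of the dihydrobenzofuran side chains.** The two hydroxymethyl groups of 30 go back to the methyl esters of 29, one hydride reduction for both. An ester at C3 makes C3 epimerisable, so the trans relation can be reached by equilibration, and it is what a diazoacetate leaves behind.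

**Outer dihydrobenzofuran.** In 29 (and its C3 epimer 28) the C2–C3 bond of the outer ring is cut, leading to aryl diazoacetate 27; forward, a rhodium carbene at C3 inserts into a benzylic C–H bond of the ring-D benzyl ether. This cut is preferred over C3–C3a or O1–C2 because it turns O1–C2 into an ordinary benzyl aryl ether and C3–C3a into an aryl–CH2 bond, and leaves one diastereotopic choice (which benzylic hydrogen) to a chiral catalyst. 27 comes from aryl acetate 26 by diazo transfer, and 26 from aryl bromide 25 by palladium-catalysed coupling with an acetate enolate equivalent. The forward sequence has to set outer C2 as S and then bring C3 to trans.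

**Inner dihydrobenzofuran.** The same cut in 25 (reached from its cis epimer 24) gives diazo ester 23 and then aryl acetate 22. Since the two rings have opposite absolute sense they cannot be closed together with one catalyst; they are closed in turn with the two antipodes of the same catalyst, and the ring-C bromine in 22–25 is the dormant handle for the second round. 22 is cut at the ring-B O–CH2 bond into silyl ether 15 and benzylic bromide 20, which already carries the ring-D benzyl ether, so ring C needs no protecting-group change. The order is dictated by the bromines: ring B must have its acetate (15) before brominated ring C arrives, so that two aryl bromides never compete in the coupling. 20 is made from 1 and 17 by way of 18 and 19, and 17 from 16.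

**Ring-B acetate and protecting groups.** 15 goes back to aryl bromide 14 (C–C coupling) and 14 to alcohol 13 (O-benzylation, because a free hydroxyl group would intercept the carbene). The bromine is therefore on ring B from the start (1), which fixes two choices: the hydrogenation catalyst must spare an aryl bromide, and palladium in the key step must choose an aryl iodide over it. The ring-B phenol is the only one unmasked alone and is a hindered triisopropylsilyl ether; ring A is benzylated because an unhindered aryl silyl ether would not be safe in the hot chloride step after the key step.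

**Oxolane C3 and C4.** 13 is traced back to 2,5-dihydrofuran 12 by removing the hydrogens at C3 and C4; forward, hydrogen adds to the tetrasubstituted C3=C4 bond opposite ring B and pushes CH2OH and the benzyl group onto the aryl face. This gives the contra-thermodynamic array from one stereocentre, which no equilibration could do. 12 comes from ester 11 (hydride reduction) and 11 from malonate 10 by loss of one ester group with migration of the exocyclic alkene into the ring.

**Key disconnection.** 10 is cut at O1–C2, C3–C4 and the bond between the benzylidene carbon and ring A, giving arylidene malonate 4, propargyl alcohol 7 and aryl iodide 6. No other set of cuts removes the ring and three skeletal bonds at once while leaving achiral building blocks two steps from commerce. The forward reaction must join them in the right order and create absolute configuration at C2 with no resident stereocentre.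

**Building blocks.** 4 is cut at its C=C bond into aldehyde 2 and dimethyl malonate 3 (Knoevenagel); 2 is the silyl ether of 1, and 6 the benzyl ether of 5.

## Alternatives that were turned down

**Alternative 1:** flavanone ring contraction for the inner dihydrobenzofuran.
- Disconnection: C3–C3a of the inner ring, read as a 1,2-shift of ring B, back to the (2R)-flavanone A2 (6-bromo-8-methoxy, acetylated outer ring already on its 2-aryl group). Flavanone C2 becomes dihydrobenzofuran C2 and the ketone carbon becomes the ester.
- Forward key step: PhI(OAc)2 and H2SO4 in trimethyl orthoformate turn A2 into its enol ether, trivalent iodine adds at C3, ring B migrates from C4 to C3 as the aryliodine group leaves, and the dialkoxycarbenium ion collapses to trans methyl ester A1.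
- For it: the trans relation comes from the rearrangement itself, the outer ring arrives in one piece, and one operation does what takes four here (coupling, diazo transfer, insertion, epimerisation). On step economy and convergence for the dihydrobenzofuran part it is the stronger plan, and it needs no rhodium.
- Against it: the 2-aryl group of A2 is ring C with a para oxygen, a better migrating group than ring B, so a competing 1,2-shift of that group is expected. C2 of a flavanone is labile through retro-oxa-Michael opening under strong acid, which also threatens the outer benzylic ether. The plan is silent on the oxolane, which would have to be joined through the ring-B bromine by a carbanion addition with no bias toward all-cis.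
- Comparison: the chosen strategy gives up some convergence but builds the oxolane in one pot with its hardest array reduced to one centre, and closes both dihydrobenzofurans under neutral, catalyst-controlled conditions whose sense is chosen independently.

**Alternative 2:** carbonyl ylide (3+2) cycloaddition.
- Disconnection: oxolane C2–C3 and C4–C5; the oxolane is the adduct of carbonyl ylide A5 (ArCH=O(+)–CH2(−), Ar = 4-allyloxy-3-methoxyphenyl, ring B) and the ring alkene of (5S)-butenolide A4, whose aryl group is ring A.
- Forward key step: A5, released in situ, adds to A4 on the face away from the C5 aryl group with its CH2 terminus at the β-carbon, giving cis-fused furofuranone A3.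
- For it: two C–C bonds and three stereocentres form in one step, and the cis ring fusion guarantees the C3/C4 cis relation. Absolute configuration comes from one centre in A4 that established asymmetric methods can supply and that is later erased when the lactone C–O bond is hydrogenolysed to the benzyl CH2. On absolute control of the oxolane it is the stronger plan, since the chosen key step relies on unproven ligand control.
- Against it: all-cis needs the ylide aryl group endo to the lactone, which is not secured for an unstabilised ylide. The γ-hydrogen of A4 is benzylic and vinylogously α to the carbonyl, so the fluoride or base that releases A5 can racemise or deconjugate A4. The later hydrogenolysis must cleave the lactone benzylic C–O bond yet spare the equally benzylic C2–O1 bond and the allyl ether.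
- Comparison: in the chosen strategy the all-cis relation follows from a steric argument (hydrogen adds anti to one aryl group) rather than an endo/exo preference, the ring comes from three simple achiral components, and no benzylic C–O bond has to be cleaved selectively.

**Alternative 3:** Parham cyclisation onto an epoxide.
- Disconnection: C3–C3a of a dihydrobenzofuran, back to aryl ether A7, in which a 4-bromo-2-iodo-6-methoxyphenyl group is bound through oxygen to the benzylic carbon of an epoxide side chain whose two stereocentres derive from a Sharpless kinetic resolution.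
- Forward key step: n-BuLi at −100 °C exchanges iodine for lithium and the aryllithium opens the epoxide at its internal carbon (5-exo, inversion) to give (2S,3R) bromide A6.
- For it: both centres come from a reagent-controlled epoxidation of predictable sense, the trans relation is fixed stereospecifically with no epimerisation, the hydroxymethyl group appears at the right oxidation level, and bromine remains as a handle. In stereochemical certainty and redox economy for one dihydrobenzofuran it is at least as strong as the carbene insertion used here.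
- Against it: iodine–lithium exchange must outrun bromine–lithium exchange and deprotonation of the benzylic ether C–H (Wittig rearrangement, elimination). The aryl ether must be made at an electron-rich secondary benzylic carbinol, where Mitsunobu displacement tends to ionise. Kinetic resolution gives up half the material, two such units would have to be chained by further organolithium chemistry on ever more functionalised material, and the all-cis oxolane is not addressed.
- Comparison: the chosen strategy replaces the cryogenic organolithium step by catalytic insertions that tolerate the full functional array, repeats one four-step cycle on the growing molecule, and solves the oxolane first.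

Key step: step 4

Assumption: which antipode of BINAP on palladium favours (2S)-10 cannot be predicted; a calibration run is expected to settle the choice.

Assumption: Rh2(S-PTTL)4 is taken to give the (2R) inner ring and Rh2(R-PTTL)4 the (2S) outer ring; if the sense is the reverse, the two catalysts change places.

## Route

Step 1
Reactants: 1 5-bromovanillin (3-bromo-4-hydroxy-5-methoxybenzaldehyde)
Product: 2 3-bromo-5-methoxy-4-(triisopropylsilyloxy)benzaldehyde
Conditions: TIPSCl, imidazole, DMAP (cat.), DMF, 40 °C
Reagents that add atoms: chlorotri(propan-2-yl)silane (TIPSCl), CC(C)[Si](Cl)(C(C)C)C(C)C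
Why: O-silylation of the phenol; this is the one protecting group that must later come off alone (fluoride), and flanked by bromine and methoxy it should be hindered enough to withstand alkoxide, amine and hot chloride.

Step 2
Reactants: 2 3-bromo-5-methoxy-4-(triisopropylsilyloxy)benzaldehyde; 3 dimethyl malonate
Product: 4 dimethyl 2-[3-bromo-5-methoxy-4-(triisopropylsilyloxy)benzylidene]malonate
Conditions: piperidine (cat.), AcOH (cat.), toluene, reflux, Dean–Stark
Reagents that add atoms: none
Why: Knoevenagel condensation driven by removal of water; the symmetrical malonate leaves no alkene isomers.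

Step 3
Reactants: 5 4-iodo-2-methoxyphenol
Product: 6 1-(benzyloxy)-4-iodo-2-methoxybenzene
Conditions: BnBr, K2CO3, DMF, rt
Reagents that add atoms: benzyl bromide, BrCc1ccccc1
Why: Williamson ether synthesis; a benzyl ether is inert to alkoxide, zerovalent palladium and hot LiCl, where an unhindered aryl silyl ether would be at risk.

Step 4
Reactants: 4 dimethyl 2-[3-bromo-5-methoxy-4-(triisopropylsilyloxy)benzylidene]malonate; 6 1-(benzyloxy)-4-iodo-2-methoxybenzene; 7 propargyl alcohol
Product: 10 dimethyl (2S,4Z)-4-[4-(benzyloxy)-3-methoxybenzylidene]-2-[3-bromo-5-methoxy-4-(triisopropylsilyloxy)phenyl]oxolane-3,3-dicarboxylate, via lithium prop-2-yn-1-olate 8 (not isolated), via lithium malonate adduct 9 (not isolated)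
Conditions: 7, n-BuLi (1 equiv), THF, 0 °C; then 4; then 6, PdCl2(BINAP) (5 mol%, the enantiomer that delivers (2S)-10, reduced beforehand with n-BuLi, 10 mol%, in THF), DMSO–THF, 20 °C
Reagents that add atoms: none
Why: Proposed new method: the closest known reaction is the racemic palladium-mediated three-component assembly of 4-arylidene oxolanes from a propargyl alkoxide, an alkylidene malonate and an aryl iodide, and the new element is a chiral bisphosphine on palladium to control C2. Alkoxide 8 adds reversibly to 4 (oxa-Michael, O1–C2) to give malonate anion 9, whose enantiomers interconvert by retro-addition. Oxidative addition of 6 to zerovalent palladium gives an arylpalladium iodide that binds the alkyne of 9; the malonate carbon attacks the activated alkyne from the side opposite the metal in a 5-exo-dig closure (C3–C4, the only ring closed), and reductive elimination from the vinyl(aryl)palladium species forms the bond to ring A with the aryl group trans to C3 (Z alkene). C2 is the only new stereocentre and is set by the ligand: the BINAP complex has to cyclise one enantiomer of 9 faster than the other while 9 racemises faster than it cyclises (dynamic kinetic resolution), which is plausible because the C2 aryl group sits above or below the forming ring next to the ligand. The step needs C- over O-attack and 5-exo over 6-endo closure, secured by the soft malonate and the terminal alkyne (palladium ends on the terminal carbon). It also needs the aryl iodide to react before the ring-B bromide, secured by the slow oxidative addition of an electron-rich, doubly ortho-substituted C–Br bond at 20 °C.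

Step 5
Reactants: 10 dimethyl (2S,4Z)-4-[4-(benzyloxy)-3-methoxybenzylidene]-2-[3-bromo-5-methoxy-4-(triisopropylsilyloxy)phenyl]oxolane-3,3-dicarboxylate
Product: 11 methyl (2S)-4-[4-(benzyloxy)-3-methoxybenzyl]-2-[3-bromo-5-methoxy-4-(triisopropylsilyloxy)phenyl]-2,5-dihydrofuran-3-carboxylate
Conditions: LiCl, H2O, DMSO, 130 °C
Reagents that add atoms: none
Why: Krapcho dealkoxycarbonylation: chloride demethylates one ester, the carboxylate loses CO2 to an extended enolate, and protonation at the benzylic carbon puts the alkene in the ring in conjugation with the remaining ester. C2 should be untouched, since its hydrogen is only cross-conjugated to the ester and β-elimination of O1 from the enolate would be a 5-endo-trig closure run backwards.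

Step 6
Reactants: 11 methyl (2S)-4-[4-(benzyloxy)-3-methoxybenzyl]-2-[3-bromo-5-methoxy-4-(triisopropylsilyloxy)phenyl]-2,5-dihydrofuran-3-carboxylate
Product: 12 {(2S)-4-[4-(benzyloxy)-3-methoxybenzyl]-2-[3-bromo-5-methoxy-4-(triisopropylsilyloxy)phenyl]-2,5-dihydrofuran-3-yl}methanol
Conditions: i-Bu2AlH, CH2Cl2, −78 → 0 °C; aq. KNaC4H4O6
Reagents that add atoms: none
Why: 1,2-reduction of the conjugated ester to the allylic alcohol with an aluminium hydride; silyl ether, benzyl ether and aryl bromide are inert.

Step 7
Reactants: 12 {(2S)-4-[4-(benzyloxy)-3-methoxybenzyl]-2-[3-bromo-5-methoxy-4-(triisopropylsilyloxy)phenyl]-2,5-dihydrofuran-3-yl}methanol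
Product: 13 {(2R,3R,4R)-4-[4-(benzyloxy)-3-methoxybenzyl]-2-[3-bromo-5-methoxy-4-(triisopropylsilyloxy)phenyl]oxolan-3-yl}methanol (all-cis)
Conditions: H2 (1–3 atm), [Ir(cod)(PCy3)(py)]PF6 (5–10 mol%), CH2Cl2, rt
Reagents that add atoms: none
Why: Hydroxyl-assisted homogeneous hydrogenation with a cationic iridium catalyst, which reduces tetrasubstituted alkenes and leaves aryl bromide and benzyl ethers alone. Both hydrogens add to the face of the flat dihydrofuran opposite the C2 aryl group, so CH2OH and the benzyl group end up cis to it (C3 and C4 set by C2). The C2 descriptor changes from S to R only because C3 drops below the aryl group in CIP rank.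

Step 8
Reactants: 13 {(2R,3R,4R)-4-[4-(benzyloxy)-3-methoxybenzyl]-2-[3-bromo-5-methoxy-4-(triisopropylsilyloxy)phenyl]oxolan-3-yl}methanol
Product: 14 (2R,3R,4R)-4-[4-(benzyloxy)-3-methoxybenzyl]-3-[(benzyloxy)methyl]-2-[3-bromo-5-methoxy-4-(triisopropylsilyloxy)phenyl]oxolane
Conditions: NaH, BnBr, Bu4NI (cat.), THF–DMF, 0 °C → rt
Reagents that add atoms: benzyl bromide, BrCc1ccccc1
Why: Williamson ether synthesis; the primary alcohol is masked against O–H insertion in the carbene steps and is released with the other benzyl ethers at the end.

Step 9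
Reactants: 14 (2R,3R,4R)-4-[4-(benzyloxy)-3-methoxybenzyl]-3-[(benzyloxy)methyl]-2-[3-bromo-5-methoxy-4-(triisopropylsilyloxy)phenyl]oxolane
Product: 15 methyl 2-{5-[(2R,3R,4R)-4-[4-(benzyloxy)-3-methoxybenzyl]-3-[(benzyloxy)methyl]oxolan-2-yl]-3-methoxy-2-(triisopropylsilyloxy)phenyl}acetate
Conditions: BrZnCH2CO2Me, [Pd(μ-Br)(P(t-Bu)3)]2 (2 mol%), THF, rt → 40 °C
Reagents that add atoms: bromo(2-methoxy-2-oxoethyl)zinc (Reformatsky reagent, prepared beforehand from methyl bromoacetate and zinc in THF), COC(=O)C[Zn]Br
Why: Palladium-catalysed cross-coupling of an aryl bromide with a zinc ester enolate (Negishi-type α-arylation with a Reformatsky reagent). The zinc enolate is too weakly basic to disturb the silyl ether or any stereocentre, and the bulky monophosphine suits the hindered ortho-silyloxy bromide.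

Step 10
Reactants: 16 4-(benzyloxy)-3-methoxybenzyl alcohol
Product: 17 4-(benzyloxy)-3-methoxybenzyl bromide
Conditions: PBr3, Et2O, 0 °C
Reagents that add atoms: phosphorus tribromide, BrP(Br)Br
Why: Conversion of a benzylic alcohol into the bromide by bromide displacement on the phosphite ester.

Step 11
Reactants: 1 5-bromovanillin; 17 4-(benzyloxy)-3-methoxybenzyl bromide
Product: 18 4-{[4-(benzyloxy)-3-methoxybenzyl]oxy}-3-bromo-5-methoxybenzaldehyde
Conditions: K2CO3, DMF, 50 °C
Reagents that add atoms: none
Why: Williamson ether synthesis; the phenoxide of 1 is alkylated by the reactive benzylic bromide, which installs the ring-D unit on the future ring C.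

Step 12
Reactants: 18 4-{[4-(benzyloxy)-3-methoxybenzyl]oxy}-3-bromo-5-methoxybenzaldehyde
Product: 19 (4-{[4-(benzyloxy)-3-methoxybenzyl]oxy}-3-bromo-5-methoxyphenyl)methanol
Conditions: NaBH4, MeOH–THF, 0 °C
Reagents that add atoms: none
Why: Borohydride reduction of the aromatic aldehyde to the benzylic alcohol.

Step 13
Reactants: 19 (4-{[4-(benzyloxy)-3-methoxybenzyl]oxy}-3-bromo-5-methoxyphenyl)methanol
Product: 20 1-{[4-(benzyloxy)-3-methoxybenzyl]oxy}-2-bromo-4-(bromomethyl)-6-methoxybenzene
Conditions: CBr4, PPh3, CH2Cl2, 0 °C
Reagents that add atoms: tetrabromomethane, BrC(Br)(Br)Br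
Why: Appel bromination; it is neutral, so the acid-labile dialkoxybenzyl aryl ether is not cleaved as it might be by HBr.

Step 14
Reactants: 15 methyl 2-{5-[(2R,3R,4R)-4-[4-(benzyloxy)-3-methoxybenzyl]-3-[(benzyloxy)methyl]oxolan-2-yl]-3-methoxy-2-(triisopropylsilyloxy)phenyl}acetate; 20 1-{[4-(benzyloxy)-3-methoxybenzyl]oxy}-2-bromo-4-(bromomethyl)-6-methoxybenzene
Product: 22 methyl 2-{2-[(4-{[4-(benzyloxy)-3-methoxybenzyl]oxy}-3-bromo-5-methoxybenzyl)oxy]-5-[(2R,3R,4R)-4-[4-(benzyloxy)-3-methoxybenzyl]-3-[(benzyloxy)methyl]oxolan-2-yl]-3-methoxyphenyl}acetate, via caesium phenolate 21 (not isolated)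
Conditions: CsF, DMF, rt → 40 °C
Reagents that add atoms: none
Why: Fluoride-induced desilylation and Williamson etherification in one pot: CsF releases phenoxide 21, which is O-alkylated by bromide 20 as it forms. The p-hydroxybenzylic ether is thus never isolated, and the O–CH2 group that will become inner C2 is now in place.

Step 15
Reactants: 22 methyl 2-{2-[(4-{[4-(benzyloxy)-3-methoxybenzyl]oxy}-3-bromo-5-methoxybenzyl)oxy]-5-[(2R,3R,4R)-4-[4-(benzyloxy)-3-methoxybenzyl]-3-[(benzyloxy)methyl]oxolan-2-yl]-3-methoxyphenyl}acetate
Product: 23 the α-diazo ester of 22, methyl 2-diazo-2-{2-[(4-{[4-(benzyloxy)-3-methoxybenzyl]oxy}-3-bromo-5-methoxybenzyl)oxy]-5-[(2R,3R,4R)-4-[4-(benzyloxy)-3-methoxybenzyl]-3-[(benzyloxy)methyl]oxolan-2-yl]-3-methoxyphenyl}acetate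
Conditions: p-ABSA, DBU, MeCN, 0 °C → rt
Reagents that add atoms: 4-acetamidobenzenesulfonyl azide (p-ABSA), CC(=O)Nc1ccc(cc1)S(=O)(=O)N=[N+]=[N-]
Why: Regitz diazo transfer: DBU deprotonates the benzylic ester position and the sulfonyl azide hands over N2, giving the donor/acceptor diazo compound.

Step 16
Reactants: 23 the α-diazo ester of 22
Product: 24 methyl (2R,3S)-2-(4-{[4-(benzyloxy)-3-methoxybenzyl]oxy}-3-bromo-5-methoxyphenyl)-5-[(2R,3R,4R)-4-[4-(benzyloxy)-3-methoxybenzyl]-3-[(benzyloxy)methyl]oxolan-2-yl]-7-methoxy-2,3-dihydro-1-benzofuran-3-carboxylate (inner ring, cis)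
Conditions: Rh2(S-PTTL)4 (dirhodium tetrakis[N-phthaloyl-(S)-tert-leucinate], 2 mol%), toluene–CH2Cl2, −60 °C
Reagents that add atoms: none
Why: Intramolecular rhodium-carbene C–H insertion of an aryl diazoacetate into the benzylic ether C–H bond five atoms away, closing the dihydrofuran ring at C2–C3. The chiral dirhodium carboxylate selects one of the two diastereotopic benzylic hydrogens and so sets C2 (R), and the concerted insertion gives the cis ester kinetically. The oxolane centres are too remote to interfere.

Step 17
Reactants: 24 the inner-ring cis ester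
Product: 25 methyl (2R,3R)-2-(4-{[4-(benzyloxy)-3-methoxybenzyl]oxy}-3-bromo-5-methoxyphenyl)-5-[(2R,3R,4R)-4-[4-(benzyloxy)-3-methoxybenzyl]-3-[(benzyloxy)methyl]oxolan-2-yl]-7-methoxy-2,3-dihydro-1-benzofuran-3-carboxylate (inner ring, trans)
Conditions: NaOMe, MeOH–THF, rt
Reagents that add atoms: none
Why: Base-mediated epimerisation α to the ester: C3 equilibrates to the more stable trans isomer under control of C2. Ring opening by loss of the aryloxide from the enolate is disfavoured, because the C2–O1 bond lies in the ring plane, orthogonal to the enolate π system.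

Step 18
Reactants: 25 the inner-ring trans ester
Product: 26 methyl (2R,3R)-2-[4-{[4-(benzyloxy)-3-methoxybenzyl]oxy}-3-methoxy-5-(2-methoxy-2-oxoethyl)phenyl]-5-[(2R,3R,4R)-4-[4-(benzyloxy)-3-methoxybenzyl]-3-[(benzyloxy)methyl]oxolan-2-yl]-7-methoxy-2,3-dihydro-1-benzofuran-3-carboxylate
Conditions: BrZnCH2CO2Me, [Pd(μ-Br)(P(t-Bu)3)]2 (2 mol%), THF, rt → 40 °C
Reagents that add atoms: bromo(2-methoxy-2-oxoethyl)zinc, COC(=O)C[Zn]Br
Why: The same Negishi-type coupling with the Reformatsky reagent, now at the ring-C bromide, the only aryl bromide left; the zinc enolate does not touch the resident ester or its α-centre.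

Step 19
Reactants: 26 the ring-C aryl acetate
Product: 27 the α-diazo ester of 26 (diazo group on the ring-C acetate carbon)
Conditions: p-ABSA, DBU, MeCN, 0 °C → rt
Reagents that add atoms: 4-acetamidobenzenesulfonyl azide (p-ABSA), CC(=O)Nc1ccc(cc1)S(=O)(=O)N=[N+]=[N-]
Why: Regitz diazo transfer at the only CH2 flanked by aryl and ester; the inner-ring ester has a tertiary α-carbon that cannot take a diazo group and is already in its stable trans form.

Step 20
Reactants: 27 the α-diazo ester of 26
Product: 28 methyl (2S,3R)-2-[4-(benzyloxy)-3-methoxyphenyl]-5-{(2R,3R)-5-[(2R,3R,4R)-4-[4-(benzyloxy)-3-methoxybenzyl]-3-[(benzyloxy)methyl]oxolan-2-yl]-7-methoxy-3-(methoxycarbonyl)-2,3-dihydro-1-benzofuran-2-yl}-7-methoxy-2,3-dihydro-1-benzofuran-3-carboxylate (outer ring cis, inner ring trans)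
Conditions: Rh2(R-PTTL)4 (dirhodium tetrakis[N-phthaloyl-(R)-tert-leucinate], 2 mol%), toluene–CH2Cl2, −60 °C
Reagents that add atoms: none
Why: The same 1,5 carbene C–H insertion, now into the ring-D benzyl ether; the antipodal catalyst selects the other diastereotopic hydrogen and sets outer C2 as S, the sense opposite to the inner ring as the target requires.

Step 21
Reactants: 28 the diester with outer ring cis
Product: 29 methyl (2S,3S)-2-[4-(benzyloxy)-3-methoxyphenyl]-5-{(2R,3R)-5-[(2R,3R,4R)-4-[4-(benzyloxy)-3-methoxybenzyl]-3-[(benzyloxy)methyl]oxolan-2-yl]-7-methoxy-3-(methoxycarbonyl)-2,3-dihydro-1-benzofuran-2-yl}-7-methoxy-2,3-dihydro-1-benzofuran-3-carboxylate (both rings trans)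
Conditions: NaOMe, MeOH–THF, rt
Reagents that add atoms: none
Why: Base-mediated epimerisation α to the outer ester brings outer C3 to trans under control of outer C2; the inner ester is already at equilibrium.

Step 22
Reactants: 29 the trans,trans diester
Product: 30 {(2S,3R)-2-[4-(benzyloxy)-3-methoxyphenyl]-5-{(2R,3S)-5-[(2R,3R,4R)-4-[4-(benzyloxy)-3-methoxybenzyl]-3-[(benzyloxy)methyl]oxolan-2-yl]-3-(hydroxymethyl)-7-methoxy-2,3-dihydro-1-benzofuran-2-yl}-7-methoxy-2,3-dihydro-1-benzofuran-3-yl}methanol
Conditions: LiAlH4, THF, −10 → 0 °C
Reagents that add atoms: none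
Why: Hydride reduction of both methyl esters to primary alcohols; no stereocentre is touched, and the C3 descriptors change (R to S inner, S to R outer) only through CIP ranking.

Step 23
Reactants: 30 the tribenzyl ether diol
Product: 31 CNP0395728.1, the target: oxolane (2R,3R,4R) all-cis, inner dihydrobenzofuran (2R,3S), outer dihydrobenzofuran (2S,3R)
Conditions: H2 (1 atm), Pd/C (10%), EtOAc–MeOH, rt
Reagents that add atoms: none
Why: Hydrogenolysis of two aryl benzyl ethers and one primary alkyl benzyl ether under neutral conditions; the three ring benzylic C–O bonds are secondary and hindered and should react more slowly, so the reaction is stopped at full debenzylation.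

## Compound list

1 | 5-bromovanillin (3-bromo-4-hydroxy-5-methoxybenzaldehyde) | COc1cc(C=O)cc(Br)c1O | starting material
2 | 3-bromo-5-methoxy-4-(triisopropylsilyloxy)benzaldehyde | COc1cc(C=O)cc(Br)c1O[Si](C(C)C)(C(C)C)C(C)C | intermediate
3 | dimethyl malonate | COC(=O)CC(=O)OC | starting material
4 | dimethyl 2-[3-bromo-5-methoxy-4-(triisopropylsilyloxy)benzylidene]malonate | COC(=O)C(=Cc1cc(OC)c(O[Si](C(C)C)(C(C)C)C(C)C)c(Br)c1)C(=O)OC | intermediate
5 | 4-iodo-2-methoxyphenol | COc1cc(I)ccc1O | starting material
6 | 1-(benzyloxy)-4-iodo-2-methoxybenzene | COc1cc(I)ccc1OCc1ccccc1 | intermediate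
7 | propargyl alcohol | C#CCO | starting material
8 | lithium prop-2-yn-1-olate (not isolated) | [Li+].[O-]CC#C | intermediate
9 | lithium malonate adduct, lithium salt of dimethyl 2-{[3-bromo-5-methoxy-4-(triisopropylsilyloxy)phenyl](prop-2-yn-1-yloxy)methyl}malonate, both enantiomers in equilibrium (not isolated) | [Li+].COC(=O)[C-](C(=O)OC)C(OCC#C)c1cc(OC)c(O[Si](C(C)C)(C(C)C)C(C)C)c(Br)c1 | intermediate
10 | dimethyl (2S,4Z)-4-[4-(benzyloxy)-3-methoxybenzylidene]-2-[3-bromo-5-methoxy-4-(triisopropylsilyloxy)phenyl]oxolane-3,3-dicarboxylate | COC(=O)C1(C(=O)OC)[C@H](c2cc(OC)c(O[Si](C(C)C)(C(C)C)C(C)C)c(Br)c2)OC/C1=C\c1ccc(OCc2ccccc2)c(OC)c1 | intermediate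
11 | methyl (2S)-4-[4-(benzyloxy)-3-methoxybenzyl]-2-[3-bromo-5-methoxy-4-(triisopropylsilyloxy)phenyl]-2,5-dihydrofuran-3-carboxylate | COC(=O)C1=C(Cc2ccc(OCc3ccccc3)c(OC)c2)CO[C@H]1c1cc(OC)c(O[Si](C(C)C)(C(C)C)C(C)C)c(Br)c1 | intermediate
12 | {(2S)-4-[4-(benzyloxy)-3-methoxybenzyl]-2-[3-bromo-5-methoxy-4-(triisopropylsilyloxy)phenyl]-2,5-dihydrofuran-3-yl}methanol | OCC1=C(Cc2ccc(OCc3ccccc3)c(OC)c2)CO[C@H]1c1cc(OC)c(O[Si](C(C)C)(C(C)C)C(C)C)c(Br)c1 | intermediate
13 | {(2R,3R,4R)-4-[4-(benzyloxy)-3-methoxybenzyl]-2-[3-bromo-5-methoxy-4-(triisopropylsilyloxy)phenyl]oxolan-3-yl}methanol | COc1cc(C[C@H]2CO[C@@H](c3cc(OC)c(O[Si](C(C)C)(C(C)C)C(C)C)c(Br)c3)[C@H]2CO)ccc1OCc1ccccc1 | intermediate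
14 | (2R,3R,4R)-4-[4-(benzyloxy)-3-methoxybenzyl]-3-[(benzyloxy)methyl]-2-[3-bromo-5-methoxy-4-(triisopropylsilyloxy)phenyl]oxolane | COc1cc(C[C@H]2CO[C@@H](c3cc(OC)c(O[Si](C(C)C)(C(C)C)C(C)C)c(Br)c3)[C@H]2COCc2ccccc2)ccc1OCc1ccccc1 | intermediate
15 | methyl 2-{5-[(2R,3R,4R)-4-[4-(benzyloxy)-3-methoxybenzyl]-3-[(benzyloxy)methyl]oxolan-2-yl]-3-methoxy-2-(triisopropylsilyloxy)phenyl}acetate | COc1cc(C[C@H]2CO[C@@H](c3cc(OC)c(O[Si](C(C)C)(C(C)C)C(C)C)c(CC(=O)OC)c3)[C@H]2COCc2ccccc2)ccc1OCc1ccccc1 | intermediate
16 | 4-(benzyloxy)-3-methoxybenzyl alcohol | COc1cc(CO)ccc1OCc1ccccc1 | starting material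
17 | 4-(benzyloxy)-3-methoxybenzyl bromide | COc1cc(CBr)ccc1OCc1ccccc1 | intermediate
18 | 4-{[4-(benzyloxy)-3-methoxybenzyl]oxy}-3-bromo-5-methoxybenzaldehyde | COc1cc(C=O)cc(Br)c1OCc1ccc(OCc2ccccc2)c(OC)c1 | intermediate
19 | (4-{[4-(benzyloxy)-3-methoxybenzyl]oxy}-3-bromo-5-methoxyphenyl)methanol | COc1cc(CO)cc(Br)c1OCc1ccc(OCc2ccccc2)c(OC)c1 | intermediate
20 | 1-{[4-(benzyloxy)-3-methoxybenzyl]oxy}-2-bromo-4-(bromomethyl)-6-methoxybenzene | COc1cc(CBr)cc(Br)c1OCc1ccc(OCc2ccccc2)c(OC)c1 | intermediate
21 | caesium phenolate of 15 after loss of the silyl group (not isolated) | [Cs+].COc1cc(C[C@H]2CO[C@@H](c3cc(OC)c([O-])c(CC(=O)OC)c3)[C@H]2COCc2ccccc2)ccc1OCc1ccccc1 | intermediate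
22 | methyl 2-{2-[(4-{[4-(benzyloxy)-3-methoxybenzyl]oxy}-3-bromo-5-methoxybenzyl)oxy]-5-[(2R,3R,4R)-4-[4-(benzyloxy)-3-methoxybenzyl]-3-[(benzyloxy)methyl]oxolan-2-yl]-3-methoxyphenyl}acetate | COc1cc(C[C@H]2CO[C@@H](c3cc(OC)c(OCc4cc(OC)c(OCc5ccc(OCc6ccccc6)c(OC)c5)c(Br)c4)c(CC(=O)OC)c3)[C@H]2COCc2ccccc2)ccc1OCc1ccccc1 | intermediate
23 | α-diazo ester of 22 | COc1cc(C[C@H]2CO[C@@H](c3cc(OC)c(OCc4cc(OC)c(OCc5ccc(OCc6ccccc6)c(OC)c5)c(Br)c4)c(C(=[N+]=[N-])C(=O)OC)c3)[C@H]2COCc2ccccc2)ccc1OCc1ccccc1 | intermediate
24 | inner-ring cis ester, methyl (2R,3S)-2-(4-{[4-(benzyloxy)-3-methoxybenzyl]oxy}-3-bromo-5-methoxyphenyl)-5-[(2R,3R,4R)-oxolan-2-yl unit as in 14]-7-methoxy-2,3-dihydro-1-benzofuran-3-carboxylate | COc1cc(C[C@H]2CO[C@@H](c3cc(OC)c4c(c3)[C@H](C(=O)OC)[C@H](c3cc(OC)c(OCc5ccc(OCc6ccccc6)c(OC)c5)c(Br)c3)O4)[C@H]2COCc2ccccc2)ccc1OCc1ccccc1 | intermediate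
25 | inner-ring trans ester, the (2R,3R) epimer of 24 | COc1cc(C[C@H]2CO[C@@H](c3cc(OC)c4c(c3)[C@@H](C(=O)OC)[C@H](c3cc(OC)c(OCc5ccc(OCc6ccccc6)c(OC)c5)c(Br)c3)O4)[C@H]2COCc2ccccc2)ccc1OCc1ccccc1 | intermediate
26 | ring-C aryl acetate, 25 with CH2CO2Me in place of bromine | COc1cc(C[C@H]2CO[C@@H](c3cc(OC)c4c(c3)[C@@H](C(=O)OC)[C@H](c3cc(OC)c(OCc5ccc(OCc6ccccc6)c(OC)c5)c(CC(=O)OC)c3)O4)[C@H]2COCc2ccccc2)ccc1OCc1ccccc1 | intermediate
27 | α-diazo ester of 26 | COc1cc(C[C@H]2CO[C@@H](c3cc(OC)c4c(c3)[C@@H](C(=O)OC)[C@H](c3cc(OC)c(OCc5ccc(OCc6ccccc6)c(OC)c5)c(C(=[N+]=[N-])C(=O)OC)c3)O4)[C@H]2COCc2ccccc2)ccc1OCc1ccccc1 | intermediate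
28 | bis(dihydrobenzofuran) diester, outer ring (2S,3R) cis, inner ring (2R,3R) trans | COc1cc(C[C@H]2CO[C@@H](c3cc(OC)c4c(c3)[C@@H](C(=O)OC)[C@H](c3cc(OC)c5c(c3)[C@@H](C(=O)OC)[C@@H](c3ccc(OCc6ccccc6)c(OC)c3)O5)O4)[C@H]2COCc2ccccc2)ccc1OCc1ccccc1 | intermediate
29 | bis(dihydrobenzofuran) diester, outer ring (2S,3S) trans, inner ring (2R,3R) trans | COc1cc(C[C@H]2CO[C@@H](c3cc(OC)c4c(c3)[C@@H](C(=O)OC)[C@H](c3cc(OC)c5c(c3)[C@H](C(=O)OC)[C@@H](c3ccc(OCc6ccccc6)c(OC)c3)O5)O4)[C@H]2COCc2ccccc2)ccc1OCc1ccccc1 | intermediate
30 | tribenzyl ether diol, outer ring (2S,3R), inner ring (2R,3S), oxolane (2R,3R,4R) | COc1cc(C[C@H]2CO[C@@H](c3cc(OC)c4c(c3)[C@@H](CO)[C@H](c3cc(OC)c5c(c3)[C@H](CO)[C@@H](c3ccc(OCc6ccccc6)c(OC)c3)O5)O4)[C@H]2COCc2ccccc2)ccc1OCc1ccccc1 | intermediate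
31 | CNP0395728.1 | COc1cc(C[C@H]2CO[C@@H](c3cc(OC)c4c(c3)[C@@H](CO)[C@H](c3cc(OC)c5c(c3)[C@H](CO)[C@@H](c3ccc(O)c(OC)c3)O5)O4)[C@H]2CO)ccc1O | target

## Step count and least certain steps

Total step count: 23. Longest linear sequence: 18 steps (steps 1, 2, 4–9 and 14–23, from 5-bromovanillin).

**Step 4 (key step, proposed new method).** The likely failure is insufficient discrimination between the two equilibrating enantiomers of 9. The stereocentre is made in the reversible oxa-Michael step, two atoms from the alkyne at which palladium acts, and a chelating bisphosphine may slow alkyne activation because iodide must leave the metal first. The fallback uses known chemistry, sets out from 4, 6 and 7 and comes back at 12. The coupling is run with PdCl2(PPh3)2 reduced by n-BuLi, the established racemic protocol, to give the racemic diester F1. LiCl in wet DMSO as in step 5 gives the racemic dihydrofuran ester F2, and i-Bu2AlH gives the racemic allylic alcohol F3. F3 is resolved by preparative chromatography on a chiral stationary phase (amylose tris(3,5-dimethylphenylcarbamate), supercritical CO2–MeOH); the (2S) enantiomer is 12 and the (2R) enantiomer F4 is set aside. Since resolution follows the hot step, any loss of configuration at C2 in the dealkoxycarbonylation also becomes harmless.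

**Step 5.** The risk is cleavage of the aryl silyl ether in hot, wet DMSO that turns mildly basic. The phenoxide para to C2 could then open the C2–O1 bond through a quinone methide and scramble C2, and the alkene migration may stop short of the conjugated isomer. The fallback sets out from 10 and returns at 11. Lithium propane-1-thiolate in HMPA–THF at room temperature removes one ester methyl group by attack at carbon, giving after acidic work-up the half-acid F5 (mixture of C3 epimers). Warming F5 in toluene with Et3N decarboxylates the β,γ-unsaturated malonic half-acid and the amine moves the alkene into conjugation. No hydroxide or halide is present at high temperature.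

**Step 7.** The tetrasubstituted alkene may be reduced slowly, and the acidic iridium hydride may instead isomerise the allylic alcohol to the aldehyde or ionise the benzylic, allylic C2–O1 bond; either would also erode facial selectivity. The fallback sets out from 11 and returns at 13. The unsaturated ester is hydrogenated over Pt/C (H2, 4 atm, EtOAc), a surface catalyst that spares aryl bromides and adds hydrogen from the face away from the aryl group, to give the all-cis saturated ester F6. F6 is reduced at once with LiAlH4 at −20 °C, without exposure to base, so that C3 is kept.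

**Step 14.** The hindered silyl ether may be cleaved slowly while the p-alkoxybenzyl bromide 20 ionises or is consumed by fluoride, and the enolisable aryl acetate may be C-alkylated. The fallback sets out from 15 and returns at 22. Bu4NF buffered with AcOH in THF at 0 °C gives the phenol F7, which is etherified with alcohol 19 under Mitsunobu conditions (PPh3, DIAD, THF), so that bromide 20 is not needed.

**Step 16.** The dirhodium catalyst may distinguish the two benzylic hydrogens poorly next to the doubly ortho-substituted aryl ether. The product would then be contaminated by the inner-ring epimeric series, which differs from the wanted one only in a remote relation and is hard to remove on silica. The fallback sets out from 23 and returns at 25. Insertion with achiral Rh2(OAc)4 in CH2Cl2 gives 24 together with its inner-ring cis diastereomer F8; NaOMe as in step 17 converts the pair into 25 and the inner-ring trans diastereomer F9, and 25 is isolated by preparative chromatography on a chiral stationary phase, which tells the two apart because their dihydrobenzofuran parts are mirror images. What is learned here about catalyst loading and temperature carries over to step 20.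

## Further compounds

F1 | step 4 | racemic dimethyl (4Z)-4-[4-(benzyloxy)-3-methoxybenzylidene]-2-[3-bromo-5-methoxy-4-(triisopropylsilyloxy)phenyl]oxolane-3,3-dicarboxylate | COC(=O)C1(C(=O)OC)C(c2cc(OC)c(O[Si](C(C)C)(C(C)C)C(C)C)c(Br)c2)OC/C1=C\c1ccc(OCc2ccccc2)c(OC)c1
F2 | step 4 | racemic methyl 4-[4-(benzyloxy)-3-methoxybenzyl]-2-[3-bromo-5-methoxy-4-(triisopropylsilyloxy)phenyl]-2,5-dihydrofuran-3-carboxylate | COC(=O)C1=C(Cc2ccc(OCc3ccccc3)c(OC)c2)COC1c1cc(OC)c(O[Si](C(C)C)(C(C)C)C(C)C)c(Br)c1
F3 | step 4 | racemic {4-[4-(benzyloxy)-3-methoxybenzyl]-2-[3-bromo-5-methoxy-4-(triisopropylsilyloxy)phenyl]-2,5-dihydrofuran-3-yl}methanol | OCC1=C(Cc2ccc(OCc3ccccc3)c(OC)c2)COC1c1cc(OC)c(O[Si](C(C)C)(C(C)C)C(C)C)c(Br)c1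
F4 | step 4 | (2R) enantiomer of 12 | OCC1=C(Cc2ccc(OCc3ccccc3)c(OC)c2)CO[C@@H]1c1cc(OC)c(O[Si](C(C)C)(C(C)C)C(C)C)c(Br)c1
F5 | step 5 | (2S,4Z)-4-[4-(benzyloxy)-3-methoxybenzylidene]-2-[3-bromo-5-methoxy-4-(triisopropylsilyloxy)phenyl]-3-(methoxycarbonyl)oxolane-3-carboxylic acid, mixture of C3 epimers | COC(=O)C1(C(O)=O)[C@H](c2cc(OC)c(O[Si](C(C)C)(C(C)C)C(C)C)c(Br)c2)OC/C1=C\c1ccc(OCc2ccccc2)c(OC)c1
F6 | step 7 | methyl (2R,3S,4R)-4-[4-(benzyloxy)-3-methoxybenzyl]-2-[3-bromo-5-methoxy-4-(triisopropylsilyloxy)phenyl]oxolane-3-carboxylate (all-cis) | COc1cc(C[C@H]2CO[C@@H](c3cc(OC)c(O[Si](C(C)C)(C(C)C)C(C)C)c(Br)c3)[C@H]2C(=O)OC)ccc1OCc1ccccc1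
F7 | step 14 | methyl 2-{5-[(2R,3R,4R)-4-[4-(benzyloxy)-3-methoxybenzyl]-3-[(benzyloxy)methyl]oxolan-2-yl]-2-hydroxy-3-methoxyphenyl}acetate | COc1cc(C[C@H]2CO[C@@H](c3cc(OC)c(O)c(CC(=O)OC)c3)[C@H]2COCc2ccccc2)ccc1OCc1ccccc1
F8 | step 16 | inner-ring (2S,3R) cis diastereomer of 24 | COc1cc(C[C@H]2CO[C@@H](c3cc(OC)c4c(c3)[C@@H](C(=O)OC)[C@@H](c3cc(OC)c(OCc5ccc(OCc6ccccc6)c(OC)c5)c(Br)c3)O4)[C@H]2COCc2ccccc2)ccc1OCc1ccccc1
F9 | step 16 | inner-ring (2S,3S) trans diastereomer of 25 | COc1cc(C[C@H]2CO[C@@H](c3cc(OC)c4c(c3)[C@H](C(=O)OC)[C@@H](c3cc(OC)c(OCc5ccc(OCc6ccccc6)c(OC)c5)c(Br)c3)O4)[C@H]2COCc2ccccc2)ccc1OCc1ccccc1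
A1 | alternative 1 | trans methyl ester of the inner dihydrobenzofuran on brominated ring B, carrying the acetylated outer ring | Brc1cc(OC)c2c(c1)[C@@H](C(=O)OC)[C@H](c1cc(OC)c3c(c1)[C@H](COC(C)=O)[C@@H](c1ccc(OC(C)=O)c(OC)c1)O3)O2
A2 | alternative 1 | (2R)-6-bromo-8-methoxyflavanone whose 2-aryl group is ring C with the acetylated outer ring | Brc1cc(OC)c2c(c1)C(=O)C[C@H](c1cc(OC)c3c(c1)[C@H](COC(C)=O)[C@@H](c1ccc(OC(C)=O)c(OC)c1)O3)O2
A3 | alternative 2 | cis-fused diaryl furofuranone holding the all-cis oxolane, lactone aryl exo | COc1cc([C@@H]3[C@H]2CO[C@@H](c4ccc(OCC=C)c(OC)c4)[C@H]2C(=O)O3)ccc1O[Si](C)(C)C(C)(C)C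
A4 | alternative 2 | (5S)-5-[4-(tert-butyldimethylsilyloxy)-3-methoxyphenyl]furan-2(5H)-one | COc1cc([C@@H]2C=CC(=O)O2)ccc1O[Si](C)(C)C(C)(C)C
A5 | alternative 2 | carbonyl ylide of the ring-B unit, (4-allyloxy-3-methoxybenzylidene)oxonium methylide | C=CCOc1ccc(C=[O+][CH2-])cc1OC
A6 | alternative 3 | (2S,3R)-5-bromo-3-(hydroxymethyl)-7-methoxy-2-[4-(tert-butyldimethylsilyloxy)-3-methoxyphenyl]-2,3-dihydrobenzofuran | Brc1cc(OC)c2c(c1)[C@H](CO)[C@@H](c1ccc(O[Si](C)(C)C(C)(C)C)c(OC)c1)O2
A7 | alternative 3 | 2-{(4-bromo-2-iodo-6-methoxyphenoxy)[4-(tert-butyldimethylsilyloxy)-3-methoxyphenyl]methyl}oxirane, configured to give A6 on cyclisation with inversion | COc1cc(Br)cc(I)c1O[C@H](c1ccc(O[Si](C)(C)C(C)(C)C)c(OC)c1)[C@@H]1CO1
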